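All runs stem from a simulated flask for an exercise, and the scatter is random.

common to all: substrate 10 mM

|  | coupling partner | temperature | remark | time |
|---|---|---|---|---|
| eta | 40 mM | −20 °C | the very flask that is asked about, followed so far |  |
| alpha | 60 mM | −14 °C | run made earlier |  |
| flask | 40.0 mM | −20 °C |  | 8.0 d |

| run | time / d | target / % |
|---|---|---|
| eta | 0.833 | 20.8 |
| eta | 2.50 | 25.2 |
| eta | 4.00 | 20.4 |
| eta | 6.00 | 17.9 |
| alpha | 2.50 | 22.2 |
| alpha | 5.00 | 22.5 |
| alpha | 8.00 | 21.9 |
| alpha | 10.0 | 22.3 |

(each reading ± 0.5 percentage points)

- target, in percent of the substrate first charged, at 8.0 d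
- the remedy with the largest gain of target, or "none" below 2 percentage points (dawn / autumn / midnight / noon / none)
- target present, in percent of the substrate first charged, after midnight
- target present, in percent of the substrate first charged, after noon

- dawn: change nothing and wait 15 d more
- autumn: at 8.0 d take out 90 % of the by-product then present, then wait 15 d
- midnight: at 8.0 d raise the temperature by 15 K, then wait 15 d
- noon: at 8.0 d add coupling partner, 100 % of the amount charged, then wait 15 d

- what is added takes up no volume worth counting
- the numbers in the tables scatter by 0.5 percentage points (one standard deviation)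

Late in the alpha run target stood flat at 22.2 %, but late in the eta run it was still falling, by 4.8 percentage points and then by 2.5 points. From those two falls I read a decay time of 1.86 d and an eta plateau of 16.6 %, which I took as my "now", give or take the scatter.

I treated both plateaus as thermodynamic control and folded them into one number, 1.44: the plateau odds ratio, which says how many times the odds c(target)/(c(charged substrate) − c(target)) grew from the eta plateau to the alpha plateau. Spread over the 6.00 K between the runs, it made a rise of 15 K multiply the eta odds by 2.47, so I reckoned 32.9 % after midnight.

One number was not enough, since the alpha run also carried more coupling partner. On a one-to-one coupling the eta charge could use at most a quarter of its coupling partner, so I assumed that the late drift was a rearrangement without coupling partner and committed to midnight, with dawn, autumn and noon staying at the plateau.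

The forecast gave 17 %, close to my "now", but it differed on the remedy: it chose noon and put midnight at 15 % and noon at 28 %, saying of its scaling of target with coupling partner “this is a judgement, since temperature and partner are confounded”.

The flask gave 16.8 % at 8.0 d. The best remedy was midnight, gaining 13 points and reaching 29.5 %, while noon gained 0.04 points and reached 16.9 %.

    intermediate ⇌ isomer of the product A (K = 3.10, k = 4.35 × 10⁻⁴ min⁻¹, Ea = 81.0 kJ mol⁻¹, ΔH = −37.0 kJ mol⁻¹)
    substrate + coupling partner → intermediate + by-product (k = 0.0317 M⁻¹ min⁻¹, Ea = 46.0 kJ mol⁻¹)
    target ⇌ isomer of the product B (K = 2.18, k = 3.14 × 10⁻⁴ min⁻¹, Ea = 84.0 kJ mol⁻¹, ΔH = −48.0 kJ mol⁻¹)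
    intermediate ⇌ target (K = 1.50, k = 9.18 × 10⁻⁴ min⁻¹, Ea = 78.0 kJ mol⁻¹, ΔH = −8.00 kJ mol⁻¹)
    (constants at −20 °C)

A neighbouring flask, the same charge at 5 °C, stood 25.0 K above the eta run, so with the plateau odds ratio I multiplied the odds by 4.51 and reckoned 47.3 %. In that neighbouring flask target reached 35.5 % at 8.0 d, less than that reckoning, and intermediate held 33.3 %.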